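Ring numbering: O1, C2 (aryl trans to the C3 arm), C3, C4, C5 (aryl cis to the C4 arm). The target is (2S,3R,4R,5R), with both aryls and the C4 arm on one face and the C3 arm on the other.
Retrosynthesis: mask the phenols as benzyl ethers. Trace the C3 CH2OH to one ester of a C3 malonate and the C4 CH2OH to an exocyclic C4=CH2. Then cut O1–C2 and C3–C4 of that 4-methylene-3,3-diester.
The cuts give an (R)-1-arylprop-2-yn-1-ol (O1, C5, C4 and the methylene carbon) and an arylidene malonate (C2, C3 and the C3 arm), both made from O-benzylvanillin.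
Enabling feature: C4–H lies on the aryl-free face, where a borane delivers hydrogen to a C4 methylene flanked by cis aryls. The C3 arm is trans to both neighbours, the thermodynamic position, so C3 can pass through a stereochemically blank gem-diester that also supplies the ring-closing carbanion.
Forward: the two fragments are joined and the only ring, the tetrahydrofuran, closes in one flask (O1–C2, then C3–C4). The two arms are then adjusted on the intact ring.
Stereochemistry: C5 comes from a lipase resolution, C2 from C5 (2,5-cis selection in the annulation), C4 from hydroboration anti to both aryls, and C3 from base equilibration of the mono-ester.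

Key step: step 5

Remark: Ar = 4-benzyloxy-3-methoxyphenyl throughout. The lipase is assumed to acylate the (R)-enantiomer of the carbinol, as the size rule for secondary alcohols (ethynyl small, aryl large) predicts.

Step 1
Reactants: 1 4-benzyloxy-3-methoxybenzaldehyde (O-benzylvanillin); 2 dimethyl malonate
Product: 3 dimethyl 2-(4-benzyloxy-3-methoxybenzylidene)malonate
Conditions: piperidine (0.1 equiv), AcOH (0.1 equiv), toluene, reflux, Dean–Stark trap
Reagents that add atoms: none
Why: Knoevenagel condensation of a non-enolisable aromatic aldehyde with a malonate is driven to completion by azeotropic removal of water, and the two identical esters leave no alkene geometry to control.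

Step 2
Reactants: 1 4-benzyloxy-3-methoxybenzaldehyde; 4 ethynylmagnesium bromide
Product: 5 rac-1-(4-benzyloxy-3-methoxyphenyl)prop-2-yn-1-ol
Conditions: HC≡CMgBr (0.5 M in THF, 1.3 equiv), THF, 0 °C to rt; aqueous quench
Reagents that add atoms: none
Why: Grignard 1,2-addition of an alkynyl nucleophile to an aromatic aldehyde is clean and gives the racemic carbinol needed for the resolution.

Step 3
Reactants: 5 rac-1-(4-benzyloxy-3-methoxyphenyl)prop-2-yn-1-ol
Product: 6 (R)-1-(4-benzyloxy-3-methoxyphenyl)prop-2-yn-1-yl acetate
Conditions: Novozym 435 (immobilised Candida antarctica lipase B), vinyl acetate (3 equiv), toluene, 40 °C, stopped just short of half conversion; chromatography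
Reagents that add atoms: vinyl acetate, CC(=O)OC=C
Why: Lipase-catalysed kinetic resolution by irreversible transesterification should acylate the enantiomer that places ethynyl in the small pocket and aryl in the large one, here (R) as for 1-arylethanols and terminal 1-arylpropargyl alcohols, so stopping early should give 6 in high enantiomeric purity while the (S)-enantiomer of 5 stays an alcohol and is separated.

Step 4
Reactants: 6 (R)-1-(4-benzyloxy-3-methoxyphenyl)prop-2-yn-1-yl acetate
Product: 7 (R)-1-(4-benzyloxy-3-methoxyphenyl)prop-2-yn-1-ol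
Conditions: K2CO3 (0.2 equiv), MeOH, 0 °C to rt
Reagents that add atoms: none
Why: Carbonate-catalysed methanolysis (transesterification) breaks only the acyl–oxygen bond, so the C–O bond at the stereocentre is untouched and the configuration is kept.

Step 5
Reactants: 7 (R)-1-(4-benzyloxy-3-methoxyphenyl)prop-2-yn-1-ol; 3 dimethyl 2-(4-benzyloxy-3-methoxybenzylidene)malonate
Product: 10 dimethyl (2R,5S)-2,5-bis(4-benzyloxy-3-methoxyphenyl)-4-methylenetetrahydrofuran-3,3-dicarboxylate (2,5-cis), via potassium malonate adduct 8 (not isolated), via alkenylcopper species 9 (not isolated)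
Conditions: 7 (1.1 equiv), 3 (1.0 equiv), KOtBu (0.15 equiv), CuI (0.10 equiv), THF, 0 °C to rt, argon
Reagents that add atoms: none
Why: Catalytic KOtBu converts 7 into its potassium alkoxide, which adds reversibly to the benzylidene carbon of 3 (oxa-Michael addition, O1–C2) to give malonate anion 8; CuI then activates the terminal alkyne, the carbanion attacks its internal carbon anti to copper (C3–C4), and alkenylcopper 9 is protonated by the next molecule of 7, which returns both the alkoxide and monovalent copper. The closest known reaction type is the base- and copper-catalysed tandem oxa-Michael addition/carbocyclisation of propargylic alcohols with alkylidene or arylidene malonates to 3-methylenetetrahydrofurans, an anionic relative of the Conia-ene reaction. The single ring formed, the tetrahydrofuran, closes 5-exo-dig, a mode allowed by the Baldwin rules and favoured over 6-endo attack because the three-atom link brings the internal alkyne carbon over the carbanion. C5 is carried over from 7 because its C–O bond is never broken, and the one new stereocentre, C2, is set relative to it: the C2 epimers of 8 should interconvert by retro-Michael/Michael steps faster than they cyclise, so the outcome reflects the two cyclisation transition states (Curtin–Hammett control). The 2,5-cis ring is needed, and the substrate favours it because allylic strain against the planar malonate keeps C2–H in the malonate plane and the C2 aryl pseudo-equatorial, while a pseudo-axial C5 aryl would meet one of the two C3 esters across the ring, so the envelope with both aryls pseudo-equatorial should be the lower one. Closure creates a quaternary C3 and is therefore irreversible, which drains the unfavourable addition equilibrium of the electron-rich acceptor, and the small amount of base at or below room temperature under argon should spare the propargylic stereocentre, the exocyclic alkene of 10 and the alkyne from oxidative coupling.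

Step 6
Reactants: 10 dimethyl (2R,5S)-2,5-bis(Ar)-4-methylenetetrahydrofuran-3,3-dicarboxylate
Product: 12 dimethyl (2R,4R,5R)-2,5-bis(4-benzyloxy-3-methoxyphenyl)-4-(hydroxymethyl)tetrahydrofuran-3,3-dicarboxylate (CH2OH cis to both aryls), via B-alkyl-9-BBN adduct 11 (not isolated)
Conditions: 9-BBN (0.5 M in THF, 2.5 equiv), THF, rt to 45 °C; then NaBO3·4H2O, THF–H2O, rt; crude product taken on at once
Reagents that add atoms: sodium perborate (oxygen atom), [Na+].[Na+].O[B-]1(O)OO[B-](O)(O)OO1; 9-BBN (its boron cage is held only in 11), B1C2CCCC1CCC2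
Why: Hydroboration–oxidation with the bulky, ester-tolerant borane places boron on the terminal carbon and delivers hydrogen to C4 from the face opposite the C5 and C2 aryls, which sets C4 with the new arm cis to both aryls, and the near-neutral perborate oxidation is chosen to keep the γ-hydroxy diester from closing to a lactone.

Step 7
Reactants: 12 dimethyl (2R,4R,5R)-2,5-bis(Ar)-4-(hydroxymethyl)tetrahydrofuran-3,3-dicarboxylate
Product: 13 dimethyl (2R,4R,5R)-2,5-bis(4-benzyloxy-3-methoxyphenyl)-4-[(triisopropylsilyloxy)methyl]tetrahydrofuran-3,3-dicarboxylate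
Conditions: TIPSOTf (1.2 equiv), 2,6-lutidine (2 equiv), CH2Cl2, −20 to 0 °C
Reagents that add atoms: triisopropylsilyl triflate, CC(C)[Si](OS(=O)(=O)C(F)(F)F)(C(C)C)C(C)C
Why: Silylation of a primary alcohol with a silyl triflate and a hindered pyridine base is fast in the cold and never forms a free alkoxide, so the alcohol is capped before it can attack the cis ester, and the triisopropylsilyl ether should outlast hot LiCl, methoxide and LiAlH4.

Step 8
Reactants: 13 dimethyl (2R,4R,5R)-2,5-bis(Ar)-4-[(triisopropylsilyloxy)methyl]tetrahydrofuran-3,3-dicarboxylate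
Product: 14 methyl (2S,4R,5R)-2,5-bis(4-benzyloxy-3-methoxyphenyl)-4-[(triisopropylsilyloxy)methyl]tetrahydrofuran-3-carboxylate, mixture of C3 epimers
Conditions: LiCl (4 equiv), H2O (2 equiv), DMSO, 150 °C
Reagents that add atoms: none
Why: In the Krapcho dealkoxycarbonylation chloride removes a methyl group by SN2 attack, the carboxylate on the crowded quaternary carbon loses CO2 and water protonates the ester enolate, which should give both C3 epimers with C2, C4 and C5 untouched.

Step 9
Reactants: 14 methyl 2,5-bis(Ar)-4-[(triisopropylsilyloxy)methyl]tetrahydrofuran-3-carboxylate, C3 epimers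
Product: 15 methyl (2S,3S,4R,5R)-2,5-bis(4-benzyloxy-3-methoxyphenyl)-4-[(triisopropylsilyloxy)methyl]tetrahydrofuran-3-carboxylate (ester trans to the C2 aryl and to the C4 arm)
Conditions: NaOMe (0.3 equiv), MeOH–THF, 40 °C
Reagents that add atoms: none
Why: Base-mediated epimerisation through the ester enolate is under thermodynamic control and should converge on the isomer with the ester trans to both neighbours, while β-elimination of O1 is held back because the ring C2–O1 bond lies near the nodal plane of the enolate (the reverse of a 5-endo-trig closure).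

Step 10
Reactants: 15 methyl (2S,3S,4R,5R)-2,5-bis(Ar)-4-[(triisopropylsilyloxy)methyl]tetrahydrofuran-3-carboxylate
Product: 16 {(2S,3R,4R,5R)-2,5-bis(4-benzyloxy-3-methoxyphenyl)-4-[(triisopropylsilyloxy)methyl]tetrahydrofuran-3-yl}methanol
Conditions: LiAlH4 (1.5 equiv), THF, 0 °C; Fieser work-up
Reagents that add atoms: none
Why: Hydride reduction of the ester to the primary alcohol leaves C3–H, the benzyl ethers and the silyl ether alone, so the configuration fixed in step 9 passes into the C3 arm.

Step 11
Reactants: 16 {(2S,3R,4R,5R)-2,5-bis(Ar)-4-[(triisopropylsilyloxy)methyl]tetrahydrofuran-3-yl}methanol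
Product: 17 [(2S,3R,4R,5R)-2,5-bis(4-benzyloxy-3-methoxyphenyl)tetrahydrofuran-3,4-diyl]dimethanol
Conditions: TBAF (1.5 equiv), THF, rt
Reagents that add atoms: none
Why: Fluoride-induced desilylation, driven by the strong Si–F bond, frees the C4 arm under non-acidic conditions that spare the acid-labile dibenzylic ether ring.

Step 12
Reactants: 17 [(2S,3R,4R,5R)-2,5-bis(Ar)tetrahydrofuran-3,4-diyl]dimethanol
Product: 18 [(2S,3R,4R,5R)-2,5-bis(4-hydroxy-3-methoxyphenyl)tetrahydrofuran-3,4-diyl]dimethanol (CNP0286218.5)
Conditions: H2 (1 atm), 10% Pd/C, EtOAc–EtOH, rt, stopped at consumption of 17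
Reagents that add atoms: none
Why: Catalytic hydrogenolysis of aryl benzyl ethers over palladium under neutral conditions at one atmosphere is much faster than cleavage of the ring benzylic C–O bonds, so timely interruption should give 18 with all four stereocentres intact.

Compound list
1 | 4-benzyloxy-3-methoxybenzaldehyde | COc1cc(C=O)ccc1OCc1ccccc1 | starting material
2 | dimethyl malonate | COC(=O)CC(=O)OC | starting material
3 | dimethyl 2-(4-benzyloxy-3-methoxybenzylidene)malonate | COC(=O)C(=Cc1ccc(OCc2ccccc2)c(OC)c1)C(=O)OC | intermediate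
4 | ethynylmagnesium bromide | C#C[Mg]Br | starting material
5 | rac-1-(4-benzyloxy-3-methoxyphenyl)prop-2-yn-1-ol | OC(c1ccc(OCc2ccccc2)c(OC)c1)C#C | intermediate
6 | (R)-1-(4-benzyloxy-3-methoxyphenyl)prop-2-yn-1-yl acetate | CC(=O)O[C@@H](c1ccc(OCc2ccccc2)c(OC)c1)C#C | intermediate
7 | (R)-1-(4-benzyloxy-3-methoxyphenyl)prop-2-yn-1-ol | O[C@@H](c1ccc(OCc2ccccc2)c(OC)c1)C#C | intermediate
8 | potassium malonate anion of the oxa-Michael adduct, (S) at the new benzylic carbon, (R) at the propargylic carbon (the epimer that closes to 10) | COc1cc([C@@H](O[C@@H](c2ccc(OCc3ccccc3)c(OC)c2)C#C)[C-](C(=O)OC)C(=O)OC)ccc1OCc1ccccc1.[K+] | intermediate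
9 | exocyclic alkenylcopper species, copper cis to C5 | COc1cc([C@H]2O[C@@H](c3ccc(OCc4ccccc4)c(OC)c3)/C(=C\[Cu])C2(C(=O)OC)C(=O)OC)ccc1OCc1ccccc1 | intermediate
10 | dimethyl (2R,5S)-2,5-bis(4-benzyloxy-3-methoxyphenyl)-4-methylenetetrahydrofuran-3,3-dicarboxylate | COc1cc([C@H]2O[C@@H](c3ccc(OCc4ccccc4)c(OC)c3)C(=C)C2(C(=O)OC)C(=O)OC)ccc1OCc1ccccc1 | intermediate
11 | B-alkyl-9-BBN adduct of 10, CH2B cis to both aryls | COc1cc([C@H]2O[C@@H](c3ccc(OCc4ccccc4)c(OC)c3)[C@@H](CB3C4CCCC3CCC4)C2(C(=O)OC)C(=O)OC)ccc1OCc1ccccc1 | intermediate
12 | dimethyl (2R,4R,5R)-2,5-bis(4-benzyloxy-3-methoxyphenyl)-4-(hydroxymethyl)tetrahydrofuran-3,3-dicarboxylate | COc1cc([C@H]2O[C@@H](c3ccc(OCc4ccccc4)c(OC)c3)[C@@H](CO)C2(C(=O)OC)C(=O)OC)ccc1OCc1ccccc1 | intermediate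
13 | dimethyl (2R,4R,5R)-2,5-bis(4-benzyloxy-3-methoxyphenyl)-4-[(triisopropylsilyloxy)methyl]tetrahydrofuran-3,3-dicarboxylate | COc1cc([C@H]2O[C@@H](c3ccc(OCc4ccccc4)c(OC)c3)[C@@H](CO[Si](C(C)C)(C(C)C)C(C)C)C2(C(=O)OC)C(=O)OC)ccc1OCc1ccccc1 | intermediate
14 | methyl (2S,4R,5R)-2,5-bis(4-benzyloxy-3-methoxyphenyl)-4-[(triisopropylsilyloxy)methyl]tetrahydrofuran-3-carboxylate, C3 epimers | COc1cc([C@H]2O[C@@H](c3ccc(OCc4ccccc4)c(OC)c3)[C@@H](CO[Si](C(C)C)(C(C)C)C(C)C)C2C(=O)OC)ccc1OCc1ccccc1 | intermediate
15 | methyl (2S,3S,4R,5R)-2,5-bis(4-benzyloxy-3-methoxyphenyl)-4-[(triisopropylsilyloxy)methyl]tetrahydrofuran-3-carboxylate | COc1cc([C@H]2O[C@@H](c3ccc(OCc4ccccc4)c(OC)c3)[C@@H](CO[Si](C(C)C)(C(C)C)C(C)C)[C@@H]2C(=O)OC)ccc1OCc1ccccc1 | intermediate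
16 | {(2S,3R,4R,5R)-2,5-bis(4-benzyloxy-3-methoxyphenyl)-4-[(triisopropylsilyloxy)methyl]tetrahydrofuran-3-yl}methanol | COc1cc([C@H]2O[C@@H](c3ccc(OCc4ccccc4)c(OC)c3)[C@@H](CO[Si](C(C)C)(C(C)C)C(C)C)[C@@H]2CO)ccc1OCc1ccccc1 | intermediate
17 | [(2S,3R,4R,5R)-2,5-bis(4-benzyloxy-3-methoxyphenyl)tetrahydrofuran-3,4-diyl]dimethanol | COc1cc([C@H]2O[C@@H](c3ccc(OCc4ccccc4)c(OC)c3)[C@@H](CO)[C@@H]2CO)ccc1OCc1ccccc1 | intermediate
18 | [(2S,3R,4R,5R)-2,5-bis(4-hydroxy-3-methoxyphenyl)tetrahydrofuran-3,4-diyl]dimethanol | COc1cc([C@H]2O[C@@H](c3ccc(O)c(OC)c3)[C@@H](CO)[C@@H]2CO)ccc1O | target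

Total step count: 12. Longest linear sequence: 11 (steps 2 to 12, from 1).

Steps most likely to fail

Step 5.
- The two cyclisation transition states may not be discriminated well enough, so 2,5-cis and 2,5-trans rings would form together.
- The adduct of the electron-rich acceptor may revert faster than it closes.
- The base may shift the exocyclic double bond into the ring or erode the propargylic stereocentre.

The fallback replaces the anionic annulation with the Lewis-acid-catalysed [3+2] cycloaddition of a donor–acceptor cyclopropane with an aldehyde. That reaction type is known to give 2,5-cis-tetrahydrofuran-3,3-dicarboxylates with inversion at the donor carbon. It sets out from 1. Wittig reaction with Ph3P=CHCHO gives (E)-3-(4-benzyloxy-3-methoxyphenyl)acrylaldehyde F1. Iminium-catalysed Michael-initiated ring closure with dimethyl bromomalonate, (S)-α,α-diphenylprolinol trimethylsilyl ether and 2,6-lutidine should give dimethyl (2S,3R)-2-(4-benzyloxy-3-methoxyphenyl)-3-formylcyclopropane-1,1-dicarboxylate F2. NaBH4 in MeOH at 0 °C gives the hydroxymethyl cyclopropane F3, and TIPSOTf/2,6-lutidine gives its triisopropylsilyl ether F4. F4 and a second portion of 1 with catalytic AlCl3 in CH2Cl2 in the cold should then combine. The aldehyde oxygen enters at the aryl-bearing carbon with inversion, which turns the trans cyclopropane into the 4,5-cis pair, and the malonate closes onto the oxocarbenium ion to the 2,5-cis ring. The route is rejoined at 13, so steps 6 and 7 are bypassed as well.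

Step 6.
- The freed alcohol may close onto the cis ester during oxidation or handling.
- Hydroboration next to the quaternary carbon may be sluggish.
- Facial discrimination may be incomplete.

The fallback makes lactonisation the intended event and does without the silyl group. It sets out from 10. Hydroboration and perborate oxidation as before, followed by catalytic DBU in toluene, drive crude 12 fully to the cis-fused γ-lactone ester F5. Krapcho dealkoxycarbonylation (LiCl, wet DMSO, heat) removes the remaining methyl ester and gives the cis-fused γ-lactone F6. NaOMe in MeOH then opens the lactone and epimerises C3. Only the cis hydroxy ester can close again, whereas methyl (2S,3S,4R,5R)-2,5-bis(4-benzyloxy-3-methoxyphenyl)-4-(hydroxymethyl)tetrahydrofuran-3-carboxylate F7 cannot. F7 is also relieved of two cis contacts, so it should accumulate, and recovered lactone can be resubmitted. LiAlH4 reduces F7 directly to 17, where the route is rejoined.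

Step 8.
- Hot chloride and water may strip the silyl ether, after which the alcohol would lactonise.
- The ester enolate formed at 150 °C may open the ring by β-elimination.

The fallback changes from alkyl–oxygen to acyl–oxygen cleavage and separates hydrolysis from decarboxylation. It sets out from 13. LiOH in THF–MeOH–H2O at 50 °C should hydrolyse only the ester on the aryl-free face and stop there, because the carboxylate shields its neighbour. This gives (2R,3R,4R,5R)-2,5-bis(4-benzyloxy-3-methoxyphenyl)-3-(methoxycarbonyl)-4-[(triisopropylsilyloxy)methyl]tetrahydrofuran-3-carboxylic acid F8. Heating F8 with Et3N in toluene at about 100 °C decarboxylates the malonic half acid without any nucleophilic salt. The route is rejoined at 14, ahead of the equilibration of step 9.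

Further compounds
F1 | step 5 | (E)-3-(4-benzyloxy-3-methoxyphenyl)acrylaldehyde | O=C/C=C/c1ccc(OCc2ccccc2)c(OC)c1
F2 | step 5 | dimethyl (2S,3R)-2-(4-benzyloxy-3-methoxyphenyl)-3-formylcyclopropane-1,1-dicarboxylate | COC(=O)C1(C(=O)OC)[C@H](c2ccc(OCc3ccccc3)c(OC)c2)[C@H]1C=O
F3 | step 5 | dimethyl (2S,3R)-2-(4-benzyloxy-3-methoxyphenyl)-3-(hydroxymethyl)cyclopropane-1,1-dicarboxylate | COC(=O)C1(C(=O)OC)[C@H](c2ccc(OCc3ccccc3)c(OC)c2)[C@H]1CO
F4 | step 5 | dimethyl (2S,3R)-2-(4-benzyloxy-3-methoxyphenyl)-3-[(triisopropylsilyloxy)methyl]cyclopropane-1,1-dicarboxylate | COC(=O)C1(C(=O)OC)[C@H](c2ccc(OCc3ccccc3)c(OC)c2)[C@H]1CO[Si](C(C)C)(C(C)C)C(C)C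
F5 | step 6 | cis-fused γ-lactone ester (lactone between the C4 CH2O and the C3 carbonyl on the aryl face, CO2Me on C3 on the other face) | COc1cc([C@H]2O[C@@H](c3ccc(OCc4ccccc4)c(OC)c3)[C@H]3COC(=O)[C@@]23C(=O)OC)ccc1OCc1ccccc1
F6 | step 6 | cis-fused γ-lactone (C3–H and C4–H on the aryl-free face) | COc1cc([C@H]2O[C@@H](c3ccc(OCc4ccccc4)c(OC)c3)[C@H]3COC(=O)[C@@H]23)ccc1OCc1ccccc1
F7 | step 6 | methyl (2S,3S,4R,5R)-2,5-bis(4-benzyloxy-3-methoxyphenyl)-4-(hydroxymethyl)tetrahydrofuran-3-carboxylate | COc1cc([C@H]2O[C@@H](c3ccc(OCc4ccccc4)c(OC)c3)[C@@H](CO)[C@@H]2C(=O)OC)ccc1OCc1ccccc1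
F8 | step 8 | (2R,3R,4R,5R)-2,5-bis(4-benzyloxy-3-methoxyphenyl)-3-(methoxycarbonyl)-4-[(triisopropylsilyloxy)methyl]tetrahydrofuran-3-carboxylic acid | COc1cc([C@H]2O[C@@H](c3ccc(OCc4ccccc4)c(OC)c3)[C@@H](CO[Si](C(C)C)(C(C)C)C(C)C)[C@@]2(C(=O)O)C(=O)OC)ccc1OCc1ccccc1
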